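The constants were drawn at random within sensible limits; no experiment stands behind them.

A waste ratio of 15.8 stands in the ochre flask as its feed begins: that many second end groups pair off into homo dimer for each one that forms a link, and this ratio is the thing to watch.

| flask | first end groups | second end groups | time | remark |
|---|---|---|---|---|
| grey | 18 mM (fed, over 1.5 min) | 18.4 mM | 40 min | all else is in the flask from the start; the feed brings no volume worth counting |
| blue | 18 mM | 18.4 mM | 40 min | everything together at the start |
| ochre | 18 mM (fed, over 15 min) | 18.4 mM | 40 min | all else is in the flask from the start; the feed brings no volume worth counting |
| green | 18 mM | 18.4 mM (fed, over 15 min) | 40 min | all else is in the flask from the start; the feed brings no volume worth counting |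

    first end groups + second end groups → links + by-product (k1 = 2.68 L mol⁻¹ s⁻¹)
    first end groups + links → side product (k2 = 0.0222 L mol⁻¹ s⁻¹)
    2 second end groups → homo dimer (k3 = 0.468 L mol⁻¹ s⁻¹)

- in percentages every species weighs as the first end groups in it: one side product counts as two
- where a step has two of a species, its rate is k times that concentration squared, and two are used at each turn
- run time (grey): 40 min

1. the flask that comes out highest in amount of links, in percent of the first end groups charged, or "all alike" when all lie within 1.5 percentage points (grey / blue / ochre / green / all alike)
2. links at the end, in percent of the first end groups charged, grey
3. links at the end, in percent of the first end groups charged, blue
4. links at the end, in percent of the first end groups charged, ochre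
5. links at the end, in percent of the first end groups charged, green

Which way do the second end groups go? Two steps compete for them, and dividing one rate by the other removes time. This gives the waste ratio, the second end groups used by dimerisation per second end group used by link formation: 2 times the dimer constant times [second end groups], over the link constant times [first end groups]. Blue starts at 0.357. In ochre the feed lasts 44 lifetimes of first end groups against the charged second end groups, so at the very start of the feed [first end groups] sits near the feed rate over the link constant times [second end groups], and the ratio starts at 15.8. By the same reckoning grey starts at 1.58. In green, [second end groups] sits near the feed rate over the link constant times [first end groups], so the ratio starts at 0.00822. My ranking of links is therefore green, blue, grey, ochre .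

What happens to the first end groups left unmatched? Second end groups exceed them by 0.400 mM, so once dimerisation takes more than that, the second end groups remaining can no longer match every first end group charged. At [first end groups] of 18 mM, links have a half-life of 28.9 min, shorter than the 40 min run, so stranded first end groups go on costing links. This reckoning gives an order, not percentages.

The forecast gives green as highest, with green 88 %, blue 72 %, grey 43 % and ochre 17 %, because feeding second end groups into first end groups “keeps them scarce and suppresses dimerisation”.

The flasks end with links at 85.9 % in green, 71.5 % in blue, 41.8 % in grey and 16.6 % in ochre, so green is highest. Ochre stands 3.6 percentage points above the forecast's low end, and its links have moved by 5 points with first end groups at 23.6 mM. At 0.572 min the ochre ratio reads 9.9, lower than its starting 15.8, and over the whole ochre run the second end groups that went to homo dimer per by-product formed come to 2.76. Grey, starting at 1.58, ends at 0.781 on the same count.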